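**Plan (labdane numbering, C1–C20)**

1. Retrosynthesis: the two acetates and the C2/C3 oxygens go back to a 3-ketone with a helper ester on C2. Ring B is cut at C9–C10, and ring A is contracted by re-forming the C2–C10 bond to give a 1-carbomethoxybicyclo[3.1.0]hexan-2-one. That bicycle is cut at C2–C1/C2–C10 (carbenoid addition), C2–C3 (acylation) and C4–C5 ([3,3] shift), leaving farnesol, an isobutyryl unit and methyl acetate.
2. Enabling feature: C10 is a methyl-bearing quaternary carbon, 1,4 to the C3 oxygen across ring A, and it carries ring B through C9. Ring A can therefore be stored as the cyclopentanone C2–C3–C4–C5–C10 with C1 as a cyclopropane methylene; the shared C2–C10 bond is a latent C10 cation / C2=C3 enolate.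
3. Forward order: farnesol chain, then the C4–C5 bond (Ireland–Claisen), then cyclopentanone plus cyclopropane in one carbenoid step, then ring A (five to six) and ring B together in the key step, then C2–OH, C3–OH and the acetates.
4. Stereochemistry: C5 comes from the chiral-boron ester-enolate Claisen. C10 and C9 follow from C5 through chair closure of the (E)-C8=C9 olefin. C2 is set by enolate oxidation anti to the C10 methyl, C3 by equatorial hydride delivery. Both (E)-olefins come from farnesol.

Key step: step 8

Assumption: the (R,R)-configured boron controller is taken to give the (3S)-acid 7; if the sense proves opposite, its (S,S)-enantiomer is used with no other change.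

**Route**

Step 1
Reactants: 1 (2E,6E)-farnesol
Product: 2 (2E,6E)-farnesyl pivalate
Conditions: pivaloyl chloride, pyridine, DMAP (cat.), CH2Cl2, 0 °C to 20 °C
Reagents that add atoms: pivaloyl chloride CC(C)(C)C(Cl)=O
Why: DMAP-catalysed esterification of the primary allylic alcohol; the pivalate has no α-hydrogen and so should survive the later enolisations, and as an ester it deactivates the C13=C14 olefin in step 8.

Step 2
Reactants: 2 (2E,6E)-farnesyl pivalate
Product: 3 (2E,6E,10E)-12-hydroxyfarnesyl pivalate
Conditions: SeO2 (0.3 equiv), t-BuOOH (3 equiv), salicylic acid (0.1 equiv), CH2Cl2, 20 °C, stopped at partial conversion, 2 recycled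
Reagents that add atoms: selenium dioxide O=[Se]=O (catalytic oxygen carrier); tert-butyl hydroperoxide CC(C)(C)OO (terminal oxidant)
Why: Catalytic SeO2 allylic oxidation (ene reaction, then [2,3]-sigmatropic shift) is known to hydroxylate the (E)-methyl of the terminal isopropylidene group of farnesyl esters, and the mechanism leaves the new allylic alcohol (E).

Step 3
Reactants: 3 (2E,6E,10E)-12-hydroxyfarnesyl pivalate
Product: 4 (2E,6E,10E)-12-(isobutyryloxy)farnesyl pivalate
Conditions: isobutyryl chloride, pyridine, DMAP (cat.), CH2Cl2, 0 °C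
Reagents that add atoms: isobutyryl chloride CC(C)C(Cl)=O
Why: Esterification of the primary allylic alcohol installs the C3/C4/gem-dimethyl unit as the acyl half of the allyl ester needed for the [3,3] shift.

Step 4
Reactants: 4 (2E,6E,10E)-12-(isobutyryloxy)farnesyl pivalate
Product: 7 (3S,6E,10E)-2,2,6,10-tetramethyl-12-(pivaloyloxy)-3-(prop-1-en-2-yl)dodeca-6,10-dienoic acid, via boron ketene acetal 5 (not isolated), via boryl carboxylate 6 (not isolated)
Conditions: (4R,5R)-2-bromo-4,5-diphenyl-1,3-bis[3,5-bis(trifluoromethyl)phenylsulfonyl]-1,3,2-diazaborolidine (1.3 equiv), i-Pr2NEt (1.5 equiv), CH2Cl2, −78 °C, then −20 to 4 °C for several days; aqueous acid work-up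
Reagents that add atoms: none
Why: Enantioselective ester-enolate Claisen rearrangement (Ireland–Claisen type): soft enolisation gives the boron ketene acetal, whose chair [3,3] shift across the (E)-C5=C10 olefin forms the C4–C5 bond and the isopropenyl group; the C2-symmetric bis-sulfonamide ligand on boron selects one olefin face and so sets C5, and the symmetrical Me2C= terminus removes any enolate-geometry issue.

Step 5
Reactants: 7 (3S)-acid
Product: 9 methyl (5S,8E,12E)-4,4,8,12-tetramethyl-3-oxo-14-(pivaloyloxy)-5-(prop-1-en-2-yl)tetradeca-8,12-dienoate, via acid chloride 8 (not isolated)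
Conditions: (COCl)2, DMF (cat.), CH2Cl2, 0 to 20 °C, concentrate; then added to LiCH2CO2Me (2.2 equiv, from methyl acetate and LiN(i-Pr)2), THF, −78 °C; aq. NH4Cl
Reagents that add atoms: methyl acetate CC(=O)OC (as its lithium enolate)
Why: Crossed Claisen acylation of an ester enolate by a non-enolisable, pivaloyl-type acid chloride (the second equivalent of enolate is taken up by the acidic product) adds C2 and the helper ester; the hindered pivalate should not compete.

Step 6
Reactants: 9 β-keto ester
Product: 10 methyl (5S,8E,12E)-2-diazo-4,4,8,12-tetramethyl-3-oxo-14-(pivaloyloxy)-5-(prop-1-en-2-yl)tetradeca-8,12-dienoate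
Conditions: 4-acetamidobenzenesulfonyl azide, Et3N, MeCN, 0 to 20 °C
Reagents that add atoms: 4-acetamidobenzenesulfonyl azide CC(=O)Nc1ccc(cc1)S(=O)(=O)N=[N+]=[N-]
Why: Regitz diazo transfer onto the active methylene of a β-keto ester.

Step 7
Reactants: 10 α-diazo-β-keto ester
Product: 11 methyl (1R,4S,5S)-4-[(3E,7E)-3,7-dimethyl-9-(pivaloyloxy)nona-3,7-dien-1-yl]-3,3,5-trimethyl-2-oxobicyclo[3.1.0]hexane-1-carboxylate (side chain trans to the cyclopropane CH2)
Conditions: Cu(acac)2 (5 mol%), toluene, 100 °C, slow addition of 10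
Reagents that add atoms: none
Why: Intramolecular cyclopropanation of a copper carbenoid onto the γ,δ-isopropenyl group closes the cyclopentanone and the cyclopropane at once; the ring fusion is necessarily cis, the C5 side chain is expected anti to the new CH2, and copper is chosen to suppress C–H insertion.

Step 8
Reactants: 11 cyclopropyl keto ester
Product: 13 methyl (2S,5S,9R,10S)-3-oxo-15-(pivaloyloxy)-ent-labda-7,13(E)-diene-2-carboxylate (enolisable at C2, drawn as the equatorial keto form), via ring-enlarged C10 cation 12 (not isolated)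
Conditions: SnCl4 (2.2 equiv), CH2Cl2, −78 to −30 °C; then H2O
Reagents that add atoms: none
Why: Proposed new method: SnCl4 bound to the β-keto ester of 11 should heterolyse the internal C2–C10 bond, the only cyclopropane bond that leaves a tertiary cation (methyl-bearing C10) beside a tin enolate (C2=C3), so that the cyclopentanone C2–C3–C4–C5–C10 grows by the former cyclopropane carbon C1 into ring A (zwitterion 12). The closest known reaction types are the Lewis-acid opening of acylcyclopropanes with participation of a remote olefin and the acid-induced thujane-to-p-menthane enlargement of 5-alkylbicyclo[3.1.0]hexan-2-ones; their union in one operation is the new element. Ring A thus arises by one-carbon ring enlargement and not by a closure, whereas ring B closes 6-endo-trig, C9 of the C8=C9 olefin bonding to C10, after which the tertiary C8 cation loses a C7 proton. C10 and C9 are controlled by the existing C5 centre through a chair transition state with the C5–C6 tether equatorial on ring A: C9 enters C10 equatorially (methyl axial, trans to H-5) and the (E)-olefin places C11 equatorial (H-9 anti to the methyl); either C5/cyclopropane diastereomer of 11 should converge if ionisation precedes closure, and the anti isomer gives the same result by backside displacement. The step needs internal over external bond cleavage (secured by the C10 methyl and the rotatable ester acceptor), 6-endo over 5-exo closure (secured by the trisubstituted C8=C9 olefin) and a stop at the bicycle (secured by the SnCl4-complexed allylic pivalate, which deactivates the C13=C14 olefin). Proton loss toward C7 in preference to C17 is the one selectivity that the substrate does not enforce.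

Step 9
Reactants: 13 bicyclic β-keto ester
Product: 14 (5S,9R,10S)-3-oxo-ent-labda-7,13(E)-dien-15-yl pivalate
Conditions: LiCl (3 equiv), H2O (2 equiv), DMSO, 130 °C
Reagents that add atoms: none
Why: Krapcho dealkoxycarbonylation (chloride attack at the ester methyl, then decarboxylation) removes the helper ester; C5, C9 and C10 are not α to the ketone and cannot epimerise.

Step 10
Reactants: 14 3-ketone
Product: 16 (2S,5S,9R,10S)-2-hydroxy-3-oxo-ent-labda-7,13(E)-dien-15-yl pivalate, via potassium enolate 15 (not isolated)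
Conditions: KN(SiMe3)2, THF, −78 °C; 2-(phenylsulfonyl)-3-phenyloxaziridine, −78 °C; aq. NH4Cl
Reagents that add atoms: 2-(phenylsulfonyl)-3-phenyloxaziridine O=S(=O)(c1ccccc1)N1OC1c1ccccc1
Why: Enolate oxidation with an N-sulfonyloxaziridine; the ketone can enolise only toward C2 (C4 is quaternary), the oxidant should approach anti to the axial C10 methyl to give the equatorial 2-hydroxyl (as known for 4,4-dimethyl-3-keto terpenoids), and neither the olefins nor the α-hydrogen-free pivalate are touched.

Step 11
Reactants: 16 α-hydroxy ketone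
Product: 17 (2S,5S,9R,10S)-2-acetoxy-3-oxo-ent-labda-7,13(E)-dien-15-yl pivalate
Conditions: Ac2O, pyridine, DMAP (cat.), CH2Cl2, 0 to 20 °C
Reagents that add atoms: acetic anhydride CC(=O)OC(C)=O
Why: Acetylation caps the C2 hydroxyl with a small, non-chelating group, so that no bulky alkoxyborate sits next to the ketone during the reduction.

Step 12
Reactants: 17 α-acetoxy ketone
Product: 19 (2S,3R,5S,9R,10S)-ent-labda-7,13(E)-diene-2,3,15-triol (2-OH equatorial, 3-OH axial, both anti to the C10 methyl), via hydroxy acetate 18 (not isolated)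
Conditions: LiBH(s-Bu)3 (1.3 equiv), THF, −78 °C; then LiAlH4 (excess), −78 to 0 °C; aq. NaOH work-up
Reagents that add atoms: none
Why: The bulky borohydride should attack the cyclohexanone from the equatorial direction (as known for 2-substituted cyclohexanones and for 4,4-dimethyl-3-keto terpenoids), giving the axial C3 alcohol cis to the C2 oxygen; LiAlH4 in the same flask then cleaves acetate and pivalate, so any acyl migration is of no consequence.

Step 13
Reactants: 19 triol
Product: 20 target, (2S,3R,5S,9R,10S)-2,15-diacetoxy-ent-labda-7,13(E)-dien-3-ol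
Conditions: Ac2O (2.3 equiv), pyridine, CH2Cl2, 0 to 20 °C, no DMAP
Reagents that add atoms: acetic anhydride CC(=O)OC(C)=O
Why: Selective acylation: the primary allylic C15 hydroxyl and the equatorial C2 hydroxyl should react, while the axial C3 hydroxyl next to the gem-dimethyl carbon is too hindered under these conditions.

**Compound list**

1 | (2E,6E)-farnesol | CC(C)=CCC/C(C)=C/CC/C(C)=C/CO | starting material
2 | (2E,6E)-farnesyl pivalate | CC(C)=CCC/C(C)=C/CC/C(C)=C/COC(=O)C(C)(C)C | intermediate
3 | (2E,6E,10E)-12-hydroxyfarnesyl pivalate | OC/C(C)=C/CC/C(C)=C/CC/C(C)=C/COC(=O)C(C)(C)C | intermediate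
4 | (2E,6E,10E)-12-(isobutyryloxy)farnesyl pivalate | CC(C)C(=O)OC/C(C)=C/CC/C(C)=C/CC/C(C)=C/COC(=O)C(C)(C)C | intermediate
5 | boron ketene acetal of 4 (O-allyl, O-boryl; boron in the (4R,5R)-diphenyl-bis(arylsulfonyl)diazaborolidine) | CC(C)=C(OC/C(C)=C/CC/C(C)=C/CC/C(C)=C/COC(=O)C(C)(C)C)OB1N(S(=O)(=O)c2cc(C(F)(F)F)cc(C(F)(F)F)c2)[C@H](c2ccccc2)[C@@H](c2ccccc2)N1S(=O)(=O)c1cc(C(F)(F)F)cc(C(F)(F)F)c1 | intermediate (not isolated)
6 | boryl carboxylate of acid 7 | O=C(OB1N(S(=O)(=O)c2cc(C(F)(F)F)cc(C(F)(F)F)c2)[C@H](c2ccccc2)[C@@H](c2ccccc2)N1S(=O)(=O)c1cc(C(F)(F)F)cc(C(F)(F)F)c1)C(C)(C)[C@@H](CC/C(C)=C/CC/C(C)=C/COC(=O)C(C)(C)C)C(C)=C | intermediate (not isolated)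
7 | (3S,6E,10E)-2,2,6,10-tetramethyl-12-(pivaloyloxy)-3-(prop-1-en-2-yl)dodeca-6,10-dienoic acid | OC(=O)C(C)(C)[C@@H](CC/C(C)=C/CC/C(C)=C/COC(=O)C(C)(C)C)C(C)=C | intermediate
8 | acid chloride of 7 | ClC(=O)C(C)(C)[C@@H](CC/C(C)=C/CC/C(C)=C/COC(=O)C(C)(C)C)C(C)=C | intermediate (not isolated)
9 | methyl (5S,8E,12E)-4,4,8,12-tetramethyl-3-oxo-14-(pivaloyloxy)-5-(prop-1-en-2-yl)tetradeca-8,12-dienoate | COC(=O)CC(=O)C(C)(C)[C@@H](CC/C(C)=C/CC/C(C)=C/COC(=O)C(C)(C)C)C(C)=C | intermediate
10 | 2-diazo derivative of 9 | COC(=O)C(=[N+]=[N-])C(=O)C(C)(C)[C@@H](CC/C(C)=C/CC/C(C)=C/COC(=O)C(C)(C)C)C(C)=C | intermediate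
11 | methyl (1R,4S,5S)-4-[(3E,7E)-3,7-dimethyl-9-(pivaloyloxy)nona-3,7-dien-1-yl]-3,3,5-trimethyl-2-oxobicyclo[3.1.0]hexane-1-carboxylate | COC(=O)[C@]12C[C@@]1(C)[C@H](CC/C(C)=C/CC/C(C)=C/COC(=O)C(C)(C)C)C(C)(C)C2=O | intermediate
12 | ring-enlarged C10 cation with tin-bound C2=C3 enolate (drawn as the free zwitterion) | COC(=O)C1=C([O-])C(C)(C)[C@@H](CC/C(C)=C/CC/C(C)=C/COC(=O)C(C)(C)C)[C+](C)C1 | intermediate (not isolated)
13 | methyl (2S,5S,9R,10S)-3-oxo-15-(pivaloyloxy)-ent-labda-7,13(E)-diene-2-carboxylate | CC(C)(C)C(=O)OC/C=C(\C)CC[C@@H]1C(C)=CC[C@@H]2C(C)(C)C(=O)[C@@H](C(=O)OC)C[C@@]12C | intermediate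
14 | (5S,9R,10S)-3-oxo-ent-labda-7,13(E)-dien-15-yl pivalate | CC(C)(C)C(=O)OC/C=C(\C)CC[C@@H]1C(C)=CC[C@@H]2C(C)(C)C(=O)CC[C@@]12C | intermediate
15 | potassium C2=C3 enolate of 14 | CC(C)(C)C(=O)OC/C=C(\C)CC[C@@H]1C(C)=CC[C@@H]2C(C)(C)C([O-])=CC[C@@]12C.[K+] | intermediate (not isolated)
16 | (2S,5S,9R,10S)-2-hydroxy-3-oxo-ent-labda-7,13(E)-dien-15-yl pivalate | CC(C)(C)C(=O)OC/C=C(\C)CC[C@@H]1C(C)=CC[C@@H]2C(C)(C)C(=O)[C@@H](O)C[C@@]12C | intermediate
17 | (2S,5S,9R,10S)-2-acetoxy-3-oxo-ent-labda-7,13(E)-dien-15-yl pivalate | CC(C)(C)C(=O)OC/C=C(\C)CC[C@@H]1C(C)=CC[C@@H]2C(C)(C)C(=O)[C@@H](OC(C)=O)C[C@@]12C | intermediate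
18 | (2S,3R,5S,9R,10S)-2-acetoxy-3-hydroxy-ent-labda-7,13(E)-dien-15-yl pivalate | CC(C)(C)C(=O)OC/C=C(\C)CC[C@@H]1C(C)=CC[C@@H]2C(C)(C)[C@@H](O)[C@@H](OC(C)=O)C[C@@]12C | intermediate (not isolated)
19 | (2S,3R,5S,9R,10S)-ent-labda-7,13(E)-diene-2,3,15-triol | OC/C=C(\C)CC[C@@H]1C(C)=CC[C@@H]2C(C)(C)[C@@H](O)[C@@H](O)C[C@@]12C | intermediate
20 | (2S,3R,5S,9R,10S)-2,15-diacetoxy-ent-labda-7,13(E)-dien-3-ol | CC(=O)OC/C=C(\C)CC[C@@H]1C(C)=CC[C@@H]2C(C)(C)[C@@H](O)[C@@H](OC(C)=O)C[C@@]12C | target

**Step count and risks**

Total steps: 13. Longest linear sequence: 13 steps from farnesol.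

Step 8 (key step). What may go wrong: cleavage of the external instead of the internal cyclopropane bond; loss of a C1 proton from the C10 cation before ring B closes; loss of the terminating proton from C17 instead of C7; or capture of the C8 cation by the C13=C14 olefin. The fallback uses known reaction types and still makes ring A by ring enlargement, but in separate operations. It sets out from 11. Acid-catalysed homoconjugate opening with elimination (p-TsOH, benzene, 60 °C; the thujane-to-p-menthane type) should give the ring-enlarged monocyclic keto ester methyl (4S)-4-[(3E,7E)-3,7-dimethyl-9-(pivaloyloxy)nona-3,7-dien-1-yl]-3,3,5-trimethyl-2-oxocyclohex-5-ene-1-carboxylate F1. Brønsted-acid cation–olefin cyclisation of F1 (ClSO3H, 2-nitropropane, −78 °C), as known for monocyclic farnesyl-type trienes, should then close ring B to give 13 together with its exocyclic 8(17)-olefin isomer F2. F2 is converged to 13 by hydrogen-atom-transfer olefin isomerisation (Co(salen)Cl, trivalent cobalt, 3 mol%, PhSiH3, benzene, 20 °C), which moves a 1,1-disubstituted olefin into the trisubstituted endocyclic position and leaves trisubstituted olefins alone. The route is rejoined at 13.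

Step 4. What may go wrong: slow or unselective soft enolisation of the hindered isobutyrate by the bulky boron reagent, giving low conversion or low enantiomeric purity. The fallback sets out from 4. A standard Ireland–Claisen rearrangement (LiN(i-Pr)2, Me3SiCl, THF, −78 to 20 °C) passes through the silyl ketene acetal F3 and the trimethylsilyl ester F4 to the racemic acid F5 on aqueous work-up. Classical resolution by crystallisation of the 1-phenylethylammonium salt F6 (amine as a single enantiomer, the one that gives the less soluble salt with the (3S)-acid), followed by acidification, returns the route to 7.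

Step 12. What may go wrong: hydride delivery along the axial instead of the equatorial direction, which would give the trans-diequatorial diol. The fallback replaces substrate control by reagent control. It sets out from 17: an oxazaborolidine-catalysed reduction (CBS reduction; (R)-B-methyl catalyst, catecholborane, toluene, −78 °C), in which the quaternary C4 acts as the large and C2 as the small flank, should give 18. LiAlH4 as before then returns the route to 19. This fallback makes no compound outside the list (F0).

**Further compounds**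

F1 | step 8 | methyl (4S)-4-[(3E,7E)-3,7-dimethyl-9-(pivaloyloxy)nona-3,7-dien-1-yl]-3,3,5-trimethyl-2-oxocyclohex-5-ene-1-carboxylate (C1 epimers and enol) | COC(=O)C1C=C(C)[C@H](CC/C(C)=C/CC/C(C)=C/COC(=O)C(C)(C)C)C(C)(C)C1=O
F2 | step 8 | methyl (2S,5S,9R,10S)-3-oxo-15-(pivaloyloxy)-ent-labda-8(17),13(E)-diene-2-carboxylate | CC(C)(C)C(=O)OC/C=C(\C)CC[C@@H]1C(=C)CC[C@@H]2C(C)(C)C(=O)[C@@H](C(=O)OC)C[C@@]12C
F3 | step 4 | trimethylsilyl ketene acetal of 4 | CC(C)=C(O[Si](C)(C)C)OC/C(C)=C/CC/C(C)=C/CC/C(C)=C/COC(=O)C(C)(C)C
F4 | step 4 | trimethylsilyl ester of the racemic acid | C[Si](C)(C)OC(=O)C(C)(C)C(CC/C(C)=C/CC/C(C)=C/COC(=O)C(C)(C)C)C(C)=C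
F5 | step 4 | racemic (6E,10E)-2,2,6,10-tetramethyl-12-(pivaloyloxy)-3-(prop-1-en-2-yl)dodeca-6,10-dienoic acid | OC(=O)C(C)(C)C(CC/C(C)=C/CC/C(C)=C/COC(=O)C(C)(C)C)C(C)=C
F6 | step 4 | 1-phenylethylammonium salt of the (3S)-acid (hand of the amine not drawn) | CC([NH3+])c1ccccc1.[O-]C(=O)C(C)(C)[C@@H](CC/C(C)=C/CC/C(C)=C/COC(=O)C(C)(C)C)C(C)=C
F0 | step 12 | none | none
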